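1. A small charge of partner, 11.4 mM, stands against 12 mM of starting material in the three flasks, and I followed who gets it.

| setting | autumn | summer | Thursday's | Wednesday's | Monday's |
|---|---|---|---|---|---|
| starting material | 12 mM | 12 mM | 12 mM | 12 mM | 12 mM |
| partner | 11.4 mM | 11.4 mM | 11.4 mM | 11.4 mM | 11.4 mM |
| second substrate | 3 mM | 12 mM | 6.00 mM | 6.00 mM | 6.00 mM |
| third substrate | 60 mM | 60 mM | 60.0 mM | 60.0 mM | 60.0 mM |
| temperature | 55 °C | 88 °C | 70 °C | 40 °C | 100 °C |
| remark | run made earlier | run made earlier |  |  |  |
| time |  |  | 12 h | 12 h | 12 h |

| run | time / h | target / % | starting material / % |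
|---|---|---|---|
| autumn | 5.00 | 60.0 | 41.9 |
| autumn | 10.0 | 58.3 | 41.2 |
| autumn | 15.0 | 58.7 | 41.3 |
| autumn | 20.0 | 58.2 | 41.7 |
| autumn | 25.0 | 57.6 | 41.5 |
| summer | 1.00 | 17.6 | 82.4 |
| summer | 2.00 | 18.0 | 81.6 |
| summer | 3.00 | 18.0 | 81.6 |
| summer | 4.00 | 18.9 | 82.8 |
| summer | 5.00 | 18.3 | 82.1 |

(readings scatter by 0.5 percentage points)

- the flask that comes out highest in amount of target, in percent of the starting material charged, or "all alike" when all lie within 1.5 percentage points (Thursday's / Wednesday's / Monday's / all alike)
- target at the end, in percent of the starting material charged, Thursday's
- target at the end, in percent of the starting material charged, Wednesday's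
- target at the end, in percent of the starting material charged, Monday's



2. The end of a run, as read: in the autumn run, target and starting material summed to about 100 % and stayed flat from the first reading at 5.00 h, with starting material at 41.5 %. I therefore took partner to be the limiting reagent, the charge that ends the run.

3. The first instants, as I pictured them: second substrate takes partner equal to its whole charge. I called what remains the spare partner, partner charged minus second substrate charged. In the autumn run that is 8.40 mM.

4. The middle: spare partner goes to starting material, with some lost to the large charge of third substrate. The autumn target averaged 58.6 %, so g, the share of spare partner that ends as target 83.7 %, was a reading of that size.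

5. My reckoning: each of the three flasks has 5.40 mM spare, so each gives about 37.6 %. The summer run is a warning: its spare partner is −0.600 mM, yet target read 18.3 %, so my figure is rough for a hot flask.

6. The forecast differed from my single figure: 39 % for Thursday's, 72 % for Wednesday's and 11 % for Monday's, with Wednesday's highest. Its ground was that “these are equilibria rather than yield-limited runs”.

7. Thursday's gave 37.2 %, Wednesday's 40.3 % and Monday's 36.7 %, so Wednesday's was highest.

    partner → decomposed reagent (k = 0.00180 min⁻¹, Ea = 109 kJ mol⁻¹)
    starting material + partner → target (k = 15.0 M⁻¹ min⁻¹, Ea = 66.0 kJ mol⁻¹)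
    second substrate + partner → second product (k = 150 M⁻¹ min⁻¹, Ea = 38.0 kJ mol⁻¹)
    third substrate + partner → third product (k = 0.510 M⁻¹ min⁻¹, Ea = 85.0 kJ mol⁻¹)
    (constants at 70 °C)

8. Monday's target stayed at 36.7 % in part because of the step from second substrate and partner to second product: without that step, Monday's target stood at 63.3 %. In Monday's, second product took 5.25 mM, and 71.5 % of the partner left over became target, less than the 83.7 % read as g in the autumn run. The neighbour of Monday's with 10 mM of second substrate made 7.29 mM of second product, so that share gives 24.5 %, and that flask gave 25.0 %.

The runs were computed on assumed constants, noise included.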